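**Remark (assumption).** The target is taken as the neutral N–H bis-phenol ketone of the given SMILES. It has no stereocentre and no stereogenic double bond, so no configuration has to be set. Compounds 1, 3 and 6 are taken as commercial; if ester 7 is bought instead of made, step 3 falls away.

## Analysis of the target

The target is a diaryl ketone with no stereocentre, so the problem is one of regiochemistry and chemoselectivity. Its benzene ring (C1–C6) carries the ketone carbon C7 at C1, hydroxyl groups at C2 and C4, a 4-methylpentyl chain at C3 between them and hydrogen at C5 and C6; C7 is bonded to C2' of a 1H-pyrrole that carries chlorine at C4' and C5' and a free N–H. The benzene ring has four contiguous substituents and is very electron-rich, so any electrophilic chlorination after it exists would attack C5 as readily as the pyrrole; both chlorines should therefore arrive with the pyrrole. Sensitive groups are the two free phenols (which normally force protection and deprotection), the acidic pyrrole N–H, and the two C–Cl bonds, which should not meet zerovalent palladium or hydrogenation catalysts. The feature that invites a bold move is the pattern C7(=O)–C1–C2(O)–C3(alkyl)–C4(O)–C5(H)–C6(H), a folded tetracarbonyl chain with C6 at the aldehyde level. In masked, cyclic form this chain is a 2-(acylmethyl)-3-alkyl-4H-pyran-4-one, which is the skeleton of maltol 1. The methyl carbon, C2, C3, C4, C5 and C6 of 1 map one by one onto C1–C6 of the benzene ring, the ring oxygen of 1 becomes the C2 hydroxyl and its carbonyl oxygen becomes the C4 hydroxyl. The difficulty is therefore to bring the 1,2,3,4-pattern, the free phenols and the chlorinated pyrrole together without protecting-group traffic on the arene.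

## Retrosynthetic reasoning

**13 ⇒ 10 (through 11 and 12).** The benzene ring is cut at C1–C6 and the oxygen on C2 is joined to C6, which turns the carbocycle into the 4-pyranone 11, carried as its N-Boc derivative 10. This cut is chosen because the precursor needs no phenol protection and its constitution fixes the whole substitution pattern. The forward reaction must open the pyranone at C6 with an alkoxide (12) and close the chain through carbon, C1 on C6, so that the aromatic ring forms as the thermodynamic sink. The same base removes the Boc group, so 13 is released unprotected in one operation.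

**10 ⇒ 5 + 8.** The C1–C7 bond is cut between the lateral CH2 of the pyranone and the ketone. The forward step is a vinylogous Claisen acylation of the lithium dienolate 9 of 5 with ester 8. The cut is placed here so that the pyrrole arrives with both chlorines already in place and no chlorination is ever needed next to an electron-rich ring. The Boc group of 8 removes the acidic N–H and makes the ester a better electrophile.

**5 ⇒ 2 + 3, and 2 ⇒ 1.** The sp2–sp3 bond between C3 of the pyranone and the chain is cut. The forward step is a B-alkyl Suzuki–Miyaura coupling of triflate 2 with the borane 4 made from alkene 3. The hydroxyl group of 1 sits exactly where the chain is needed, so 1 supplies all six future ring carbons and the handle for the chain. This is also the only palladium step, and it comes before any C–Cl bond is present.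

**8 ⇒ 7 ⇒ 6.** The acyl donor is traced back by N-acylation and esterification to the commercial dichloropyrrole acid 6. Both steps are functional-group operations.

## Alternatives that were turned down

**Alternative 1:** The textbook cut is the C1–C7 bond. The forward key step is a Friedel–Crafts acylation of 1,3-dimethoxy-2-(4-methylpentyl)benzene A1 with acid 6 activated as its acyl cation. It gives the dimethoxy ketone A2, which is then demethylated with BBr3. The symmetry of A1 makes the regiochemistry trivial and the route is short. It was turned down for three reasons:
- The electrophile is a pyrrole-2-carbonyl cation, a vinylogous carbamoyl cation stabilised by the ring nitrogen, so it is weak, while its own N–H and C3' can be acylated.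
- Two steps are spent on methyl ethers, and the ether at C4 of A2 has no chelation assistance and needs excess BBr3 in the presence of the chlorinated pyrrole.
- It builds no ring; it is the route most chemists would draw first.

**Alternative 2:** C1–C7 and C7–C2' are cut together. The forward key step is a three-component carbonylative Suzuki–Miyaura coupling of 1-iodo-2,4-bis(methoxymethoxy)-3-(4-methylpentyl)benzene A3, CO and [1-(tert-butoxycarbonyl)-1H-pyrrol-2-yl]boronic acid A4 to give ketone A5, then dichlorination with SO2Cl2 and deprotection. It was turned down because the chlorines cannot ride through the coupling on the boron partner A4, and chlorination of A5 must distinguish pyrrole C4'/C5' from the benzene C5, which is ortho and para to two oxygens. Boronic acid A4, like other 2-pyrrolylboronic acids, is also prone to protodeboronation and to direct coupling with iodide A3 without CO. With protection, iodination and deprotection the route needs seven or more steps.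

**Alternative 3:** The ring is cut at C1–C6, as in the chosen route, and in addition at C3–C4, with both fragments acyclic. The forward key step is a [3+3] Michael–Claisen annulation of 1-(4,5-dichloro-1H-pyrrol-2-yl)-8-methylnonane-1,3-dione A6 with methyl propiolate. After Michael addition of the central carbon of A6, the adduct A7 has its ester deactivated by conjugation with the extended enolate, and the gamma carbon of A7 can attack only as a dianion. Closure through the enol oxygen to the 2-pyranone A8 is therefore expected to win. The pyrrole N–H of A6 also adds to the alkynoate. If the gamma carbanion of A6 is formed first, it adds to the alkyne and the annulation leads to the 2,6-dihydroxy isomer A9. The chosen route uses the same polyketide logic but locks the regiochemistry in a heteroaromatic ring.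

Key step: step 6

## Route

**Step 1**
Reactants: 1 maltol (3-hydroxy-2-methyl-4H-pyran-4-one)
Product: 2 2-methyl-4-oxo-4H-pyran-3-yl trifluoromethanesulfonate
Conditions: Tf2O, pyridine, CH2Cl2, −10 to 0 °C
Reagents that add atoms: trifluoromethanesulfonic anhydride, O=S(=O)(OS(=O)(=O)C(F)(F)F)C(F)(F)F
Why: O-Sulfonylation of the only hydroxyl group, an acidic enol, should be fast and clean; it turns C3 into a vinyl triflate for cross-coupling.

**Step 2**
Reactants: 2 2-methyl-4-oxo-4H-pyran-3-yl trifluoromethanesulfonate, 3 4-methylpent-1-ene
Product: 5 2-methyl-3-(4-methylpentyl)-4H-pyran-4-one, via alkylborane 4 (not isolated)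
Conditions: 3, 9-BBN-H, THF, 0 °C to rt; then 2, PdCl2(dppf) (5 mol %), K3PO4 (3 M aq.), DMF, 50 °C
Reagents that add atoms: none
Why: B-alkyl Suzuki–Miyaura coupling: anti-Markovnikov hydroboration gives the primary borane 4, zerovalent palladium inserts readily into the C–OTf bond alpha to the pyranone carbonyl, and the wide-bite-angle dppf ligand favours reductive elimination over beta-hydride elimination; no C–Cl bond is present yet.

**Step 3**
Reactants: 6 4,5-dichloro-1H-pyrrole-2-carboxylic acid
Product: 7 methyl 4,5-dichloro-1H-pyrrole-2-carboxylate
Conditions: MeOH, H2SO4 (cat.), 65 °C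
Reagents that add atoms: methanol, CO
Why: Fischer esterification; the two chlorines deactivate the pyrrole towards C-protonation, so acid-induced decarboxylation should not compete.

**Step 4**
Reactants: 7 methyl 4,5-dichloro-1H-pyrrole-2-carboxylate
Product: 8 1-tert-butyl 2-methyl 4,5-dichloro-1H-pyrrole-1,2-dicarboxylate
Conditions: Boc2O, DMAP (cat.), Et3N, MeCN, rt
Reagents that add atoms: di-tert-butyl dicarbonate, CC(C)(C)OC(=O)OC(=O)OC(C)(C)C
Why: DMAP-catalysed N-acylation of an acidic pyrrole N–H; the carbamate removes the acidic proton and the nitrogen lone-pair donation that would deactivate the ester in step 5.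

**Step 5**
Reactants: 5 2-methyl-3-(4-methylpentyl)-4H-pyran-4-one, 8 1-tert-butyl 2-methyl 4,5-dichloro-1H-pyrrole-1,2-dicarboxylate
Product: 10 tert-butyl 2,3-dichloro-5-{[3-(4-methylpentyl)-4-oxo-4H-pyran-2-yl]acetyl}-1H-pyrrole-1-carboxylate, via lithium dienolate 9 (not isolated)
Conditions: 5, LiN(SiMe3)2 (2.2 equiv), THF, −78 °C; then 8, −78 to −40 °C; aq. NH4Cl
Reagents that add atoms: none
Why: Vinylogous (lateral) Claisen condensation: the C2 methyl group is the only gamma position of the vinylogous ester and is deprotonated to dienolate 9, which attacks the unhindered methyl ester of 8 in preference to the tert-butyl carbamate; the second equivalent of base stores 10 as its enolate and prevents double acylation.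

**Step 6**
Reactants: 10 tert-butyl 2,3-dichloro-5-{[3-(4-methylpentyl)-4-oxo-4H-pyran-2-yl]acetyl}-1H-pyrrole-1-carboxylate
Product: 13 (4,5-dichloro-1H-pyrrol-2-yl)[2,4-dihydroxy-3-(4-methylpentyl)phenyl]methanone, via N–H acylmethylpyranone 11 (not isolated), via open-chain methoxyenone 12 (not isolated)
Conditions: NaOMe (5 equiv), MeOH, 65 °C; then 1 M aq. HCl
Reagents that add atoms: none
Why: Methoxide first cleaves the Boc group from the electron-poor pyrrole nitrogen to give 11, then adds to C6, the only unsubstituted carbon next to the ring oxygen, and the adduct opens by retro-oxa-Michael cleavage of the O1–C6 bond to the methoxyenone 12, in which the former ring oxygen is the C2 carbonyl and the methoxy group comes from the base. The doubly activated carbon between the pyrrolyl ketone and the C2 carbonyl (the former lateral CH2, future C1) then adds to C6 and expels methoxide, which closes the only ring of the step, the benzene ring, through the C1–C6 bond in a 6-endo-trig addition–elimination; two enolisations give the resorcinol, stored as its phenoxide. The closest known reaction type is the base-induced conversion of 2-methyl- and 2-(acylmethyl)-4-pyranones into resorcinols by ring opening and intramolecular aldol condensation, the polyketide-type pyranone-to-benzene ring transformation. No stereocentre is formed. The step needs closure of C1 on C6 and no other: C6 is the only electrophilic carbon at six-ring distance from C1, C5 is held as a vinyl ether carbon in 12 and cannot attack the pyrrolyl ketone, closure through oxygen only returns 11 reversibly, and every event before aromatisation is reversible. Anhydrous methoxide rather than hydroxide keeps C6 as an enol ether and so avoids retro-Claisen loss of C6 as formate. The substitution pattern of 13 (acyl at C1, hydroxyl at C2 and C4, chain at C3) is fixed by the constitution of 10.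

## Compound list

1 | maltol (3-hydroxy-2-methyl-4H-pyran-4-one) | CC1=C(O)C(=O)C=CO1 | starting material
2 | 2-methyl-4-oxo-4H-pyran-3-yl trifluoromethanesulfonate | CC1=C(OS(=O)(=O)C(F)(F)F)C(=O)C=CO1 | intermediate
3 | 4-methylpent-1-ene | C=CCC(C)C | starting material
4 | B-(4-methylpentyl)-9-borabicyclo[3.3.1]nonane | CC(C)CCCB1C2CCCC1CCC2 | intermediate
5 | 2-methyl-3-(4-methylpentyl)-4H-pyran-4-one | CC1=C(CCCC(C)C)C(=O)C=CO1 | intermediate
6 | 4,5-dichloro-1H-pyrrole-2-carboxylic acid | OC(=O)c1cc(Cl)c(Cl)[nH]1 | starting material
7 | methyl 4,5-dichloro-1H-pyrrole-2-carboxylate | COC(=O)c1cc(Cl)c(Cl)[nH]1 | intermediate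
8 | 1-tert-butyl 2-methyl 4,5-dichloro-1H-pyrrole-1,2-dicarboxylate | COC(=O)c1cc(Cl)c(Cl)n1C(=O)OC(C)(C)C | intermediate
9 | lithium 2-methylidene-3-(4-methylpentyl)-2H-pyran-4-olate | [Li+].C=C1OC=CC([O-])=C1CCCC(C)C | intermediate
10 | tert-butyl 2,3-dichloro-5-{[3-(4-methylpentyl)-4-oxo-4H-pyran-2-yl]acetyl}-1H-pyrrole-1-carboxylate | CC(C)CCCC1=C(CC(=O)c2cc(Cl)c(Cl)n2C(=O)OC(C)(C)C)OC=CC1=O | intermediate
11 | 2-[2-(4,5-dichloro-1H-pyrrol-2-yl)-2-oxoethyl]-3-(4-methylpentyl)-4H-pyran-4-one | CC(C)CCCC1=C(CC(=O)c2cc(Cl)c(Cl)[nH]2)OC=CC1=O | intermediate
12 | (6E)-1-(4,5-dichloro-1H-pyrrol-2-yl)-7-methoxy-4-(4-methylpentyl)hept-6-ene-1,3,5-trione (geometry without consequence) | CO/C=C/C(=O)C(CCCC(C)C)C(=O)CC(=O)c1cc(Cl)c(Cl)[nH]1 | intermediate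
13 | (4,5-dichloro-1H-pyrrol-2-yl)[2,4-dihydroxy-3-(4-methylpentyl)phenyl]methanone | CC(C)CCCc1c(O)ccc(C(=O)c2cc(Cl)c(Cl)[nH]2)c1O | target

## Step count and risk

Total step count: 6. Longest linear sequence: 4 steps (steps 1, 2, 5, 6 from 1; equally steps 3, 4, 5, 6 from 6).

**Step 6 (key step).** Three things are most likely to go wrong.
- The reaction may stall, because under excess methoxide the substrate sits as an unreactive dianion (pyrrolide plus lateral enolate) and ring opening at C6 can only pass through a minor, less deprotonated form.
- The open chain may fragment by retro-Claisen attack of methoxide at a chain carbonyl.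
- The pyrrolide nitrogen may add to C2 of the pyranone, which would lead to a ring switch with an N–aryl bond.

The fallback sets out from 10 and returns at 13. The Boc group is removed with CF3CO2H in CH2Cl2 and 11 is isolated. Pyrrolidine in EtOH at rt then opens the pyranone at C6 as a neutral nucleophile to give the enaminone (6E)-1-(4,5-dichloro-1H-pyrrol-2-yl)-4-(4-methylpentyl)-7-(pyrrolidin-1-yl)hept-6-ene-1,3,5-trione F1 as an open-chain intermediate. Warming F1 in AcOH at 80 °C should close C1 on the protonated vinylogous amide carbon C6, expel pyrrolidine and aromatise to 13. In this sequence the pyrrole stays N–H and no polyanion is involved.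

**Step 5.** The dienolate may attack the carbamate carbonyl (Boc transfer) instead of the ester, be quenched by proton transfer, or add to a second pyranone. The fallback sets out from 5 and 6 and returns at 13; it reverses the order of ring formation and acylation. Compound 5 is subjected to the alkoxide ring transformation of step 6 (NaOMe, MeOH, 65 °C), in which the methyl ketone carbon closes on C6, to give 2-(4-methylpentyl)benzene-1,3-diol F2 as the free resorcinol. The resorcinol F2 is then C-acylated with acid 6 in BF3·OEt2 at 90 °C (Friedel–Crafts acylation with O-acyl to C-acyl migration). Both free positions ortho and para to the hydroxyl groups of F2 are equivalent, so only 13 can form.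

**Step 2.** Transmetalation of the alkylborane may be slow, with beta-hydride elimination, sulfur–oxygen hydrolysis of the triflate back to 1, or base-induced opening of the pyranone taking over. The fallback sets out from 2 and returns at 5. A Sonogashira coupling of 2 with 4-methylpent-1-yne (PdCl2(PPh3)2, CuI, Et3N, THF, rt to 50 °C) gives 2-methyl-3-(4-methylpent-1-yn-1-yl)-4H-pyran-4-one F3 as the alkynylpyranone. Hydrogenation of the triple bond of F3 (H2, 1 atm, Pd/C, EtOAc) then gives 5; no C–Cl bond is present at this stage. The approach avoids sp3 transmetalation and aqueous base.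

## Further compounds

F1 | step 6 | (6E)-1-(4,5-dichloro-1H-pyrrol-2-yl)-4-(4-methylpentyl)-7-(pyrrolidin-1-yl)hept-6-ene-1,3,5-trione | O=C(/C=C/N1CCCC1)C(CCCC(C)C)C(=O)CC(=O)c1cc(Cl)c(Cl)[nH]1
F2 | step 5 | 2-(4-methylpentyl)benzene-1,3-diol | CC(C)CCCc1c(O)cccc1O
F3 | step 2 | 2-methyl-3-(4-methylpent-1-yn-1-yl)-4H-pyran-4-one | CC1=C(C#CCC(C)C)C(=O)C=CO1
A1 | alternative 1 | 1,3-dimethoxy-2-(4-methylpentyl)benzene | COc1cccc(OC)c1CCCC(C)C
A2 | alternative 1 | (4,5-dichloro-1H-pyrrol-2-yl)[2,4-dimethoxy-3-(4-methylpentyl)phenyl]methanone | COc1ccc(C(=O)c2cc(Cl)c(Cl)[nH]2)c(OC)c1CCCC(C)C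
A3 | alternative 2 | 1-iodo-2,4-bis(methoxymethoxy)-3-(4-methylpentyl)benzene | COCOc1ccc(I)c(OCOC)c1CCCC(C)C
A4 | alternative 2 | [1-(tert-butoxycarbonyl)-1H-pyrrol-2-yl]boronic acid | CC(C)(C)OC(=O)n1cccc1B(O)O
A5 | alternative 2 | tert-butyl 2-[2,4-bis(methoxymethoxy)-3-(4-methylpentyl)benzoyl]-1H-pyrrole-1-carboxylate | COCOc1ccc(C(=O)c2cccn2C(=O)OC(C)(C)C)c(OCOC)c1CCCC(C)C
A6 | alternative 3 | 1-(4,5-dichloro-1H-pyrrol-2-yl)-8-methylnonane-1,3-dione | CC(C)CCCCC(=O)CC(=O)c1cc(Cl)c(Cl)[nH]1
A7 | alternative 3 | methyl (2E)-4-(4,5-dichloro-1H-pyrrole-2-carbonyl)-10-methyl-5-oxoundec-2-enoate | COC(=O)/C=C/C(C(=O)c1cc(Cl)c(Cl)[nH]1)C(=O)CCCCC(C)C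
A8 | alternative 3 | 5-(4,5-dichloro-1H-pyrrole-2-carbonyl)-6-(5-methylhexyl)-2H-pyran-2-one | O=C1C=CC(C(=O)c2cc(Cl)c(Cl)[nH]2)=C(CCCCC(C)C)O1
A9 | alternative 3 | (4,5-dichloro-1H-pyrrol-2-yl)[2,6-dihydroxy-3-(4-methylpentyl)phenyl]methanone | CC(C)CCCc1ccc(O)c(C(=O)c2cc(Cl)c(Cl)[nH]2)c1O
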